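**Plan**

1. Cuts: the four bonds that tie a four-carbon chain C1–C4 [C1H(4-hydroxyphenyl)–C2H–C3H–C4H(4-hydroxyphenyl)] to two 2,3-diaryl-2,3-dihydrobenzofuran units (one trans, one cis); then the furan C-2/C-3 hydrogens of both units (back to one common benzofuran); last the aryl–O bond (O-1 to C-7a) of that benzofuran.
2. Enabling feature: in each benzofuran benzene ring, C-3a has the furan oxygen on one ortho carbon (C-7a) and a chain carbon on the other (C-4), with the phenol oxygen para (C-6). A 4-benzyloxy-3,5-dichlorophenyl group joined through one carbon can therefore take up O, and later C, at its two ortho carbons by two successive arynes, each attacked meta to the benzyloxy group.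
3. Forward: two ketone α-arylations, aryne O-arylation to the benzofuran (both aryl–O bonds of the target), asymmetric cis-hydrogenation, acid epimerisation of part of it to the trans unit. Then C1 of a keto-alcohol chain + trans unit (Friedel–Crafts), first eight-membered ring (C3 enolate + aryne), C4 + cis unit (Friedel–Crafts), second eight-membered ring (C2 vinylogous phenoxide + aryne), transfer hydrogenation, debenzylation.
4. Stereochemistry: furan C-3 of both units and the cis C-2 come from the one hydrogenation, the trans C-2 from the epimerisation; C3/C4 are set in step 12 and C2/C1 in step 15 by acid-catalysed additions to the rigid core.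
5. Ring size: at each eight-ring closure only one carbon nucleophile and one aryne are present, so a seven-membered ring cannot form.

Key step: step 4

Assumption: benzylic cations attack the 3,5-bis(benzyloxy)phenyl ring at C-2 (para to one benzyloxy group, ortho to the ring substituent), as halogenation and acylation of 5-alkylresorcinol diethers do.

**Route**

Step 1
Reactants: 1 4-bromo-2,6-dichlorophenol
Product: 2 2-(benzyloxy)-5-bromo-1,3-dichlorobenzene
Conditions: BnBr, K2CO3, DMF, rt
Reagents that add atoms: benzyl bromide, BrCc1ccccc1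
Why: Williamson ether synthesis; the acidic 2,6-dichlorophenoxide should alkylate cleanly on oxygen.

Step 2
Reactants: 3 1-[4-(benzyloxy)phenyl]ethanone; 4 1,3-bis(benzyloxy)-5-bromobenzene
Product: 5 deoxybenzoin 1-[4-(benzyloxy)phenyl]-2-[3,5-bis(benzyloxy)phenyl]ethan-1-one
Conditions: ketone in excess (1.5 equiv), Pd2(dba)3 (cat.), Xantphos, NaOtBu, toluene, 80 °C
Reagents that add atoms: none
Why: Palladium-catalysed ketone α-arylation; excess ketone and the wide-bite-angle ligand should hold it at mono-arylation.

Step 3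
Reactants: 5 deoxybenzoin; 2 aryl bromide
Product: 6 racemic 1,2,2-triarylethanone
Conditions: Pd(OAc)2 (cat.), P(t-Bu)3·HBF4, NaOtBu, toluene, 70 °C
Reagents that add atoms: none
Why: Second palladium-catalysed α-arylation (deoxybenzoin to 1,2,2-triarylethanone); oxidative addition should take the C–Br bond and leave both hindered C–Cl bonds, and the new centre need not be controlled because step 4 flattens it.

Step 4
Reactants: 6 triarylethanone
Product: 8 6-(benzyloxy)-2-[4-(benzyloxy)phenyl]-3-[3,5-bis(benzyloxy)phenyl]-5-chloro-1-benzofuran, via chloroaryne 7 (not isolated)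
Conditions: lithium 2,2,6,6-tetramethylpiperidide (2.2 equiv), THF, −78 to 0 °C; aq NH4Cl
Reagents that add atoms: none
Why: The amide base forms the enolate of 6 and then removes a ring hydrogen ortho to chlorine, loss of LiCl gives aryne 7, the enolate oxygen adds in the ring plane to the aryne carbon next to the ring junction, and the resulting C-7 aryllithium is protonated on work-up. The closest known reaction type is the aryne ring closure of a tethered oxygen anion (an alkoxide or the oxygen of an amide anion) onto an aryne made from a meta-haloarene, together with the lithium-amide-mediated arylation of enolates by chloroarenes through arynes. The furan ring closes in a 5-exo-dig sense, the only mode open to the enolate because attack through carbon would give a three-membered ring. No stereocentre is formed: the racemic centre of 6 is planarised, and the furan stereocentres of both units are set later from this one benzofuran, by catalyst control in the hydrogenation of step 5 and by thermodynamic control in the epimerisation of step 6. The selectivities needed are attack at the aryne carbon meta to the benzyloxy group, a single aryne event and an enolate geometry with oxygen cis to the chloroaryl ring: the benzyloxy group beside the triple bond polarises the aryne so that charge develops ortho to oxygen and the tether reaches only this carbon, the two chlorines are equivalent before the first elimination and the C-7-lithiated product should resist a second ortho-deprotonation so that the second chlorine survives for steps 10 and 14, and the doubly benzylic enolate is expected to interconvert its two geometries on warming by rotation through a diarylmethyl-anion-like transition state.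

Step 5
Reactants: 8 benzofuran
Product: 9 (2R,3S)-cis-dihydrobenzofuran (cis unit)
Conditions: Ru(cod)(2-methylallyl)2 (cat.), enantiopure SINpEt·HBF4 [1,3-bis(1-(naphthalen-1-yl)ethyl)-4,5-dihydroimidazolium tetrafluoroborate], KOtBu, H2 (80 bar), toluene, 40 °C
Reagents that add atoms: none
Why: Ruthenium–N-heterocyclic-carbene asymmetric hydrogenation of the benzofuran C2=C3 bond; syn delivery of H2 gives the cis isomer, the ligand enantiomer is chosen to give (2R,3S), and the homogeneous catalyst should spare the aryl chloride and the benzyl ethers.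

Step 6
Reactants: 9 cis unit
Product: 10 (2S,3S)-trans-dihydrobenzofuran (trans unit)
Conditions: CF3CO2H (10 mol%), CH2Cl2, 0 °C to rt
Reagents that add atoms: none
Why: Acid-mediated epimerisation at C-2 (applied to the part of the cis unit that is needed as the trans unit) by reversible heterolysis of the benzylic C2–O bond (4-benzyloxybenzyl cation and phenol) and reclosure to the more stable trans isomer; mild acid and short contact should keep C-3 from exchanging.

Step 7
Reactants: 11 4-(4-hydroxyphenyl)-4-oxobutanoic acid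
Product: 13 racemic 5-(4-hydroxyphenyl)oxolan-2-one, via hydroxy acid 12 (not isolated)
Conditions: NaBH4, aq NaOH, rt; then aq HCl, 60 °C
Reagents that add atoms: none
Why: Borohydride reduction of the aryl ketone followed by acid-catalysed γ-lactonisation with loss of water.

Step 8
Reactants: 13 lactone; 14 1-(benzyloxy)-4-bromobenzene
Product: 16 racemic 1-[4-(benzyloxy)phenyl]-4-hydroxy-4-(4-hydroxyphenyl)butan-1-one, via aryllithium 15 (not isolated)
Conditions: aryl bromide (2.2 equiv), n-BuLi, THF, −78 °C; then lactone, −78 °C; aq NH4Cl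
Reagents that add atoms: none
Why: Bromine–lithium exchange, then addition of the aryllithium to the lactone, which should stop at the lactolate at −78 °C and give the hydroxy ketone on work-up; the first equivalent deprotonates the phenol.

Step 9
Reactants: 16 keto-alcohol; 10 trans unit
Product: 17 chain ketone carrying the trans unit on C1 (C1 R)
Conditions: TRIP [3,3'-bis(2,4,6-triisopropylphenyl)-1,1'-binaphthyl-2,2'-diyl hydrogen phosphate] (10 mol%), CH2Cl2, 4 Å MS, 0 °C
Reagents that add atoms: none
Why: Chiral-phosphoric-acid-catalysed Friedel–Crafts 1,6-addition to a p-quinone methide formed in situ from the 4-hydroxybenzylic alcohol by loss of water; the resorcinol ring of the trans unit should react at C-2, and the catalyst enantiomer is chosen to give C1 R, a centre that is only temporary (flattened in step 13).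

Step 10
Reactants: 17 chain ketone
Product: 19 ketone of the first eight-membered ring (chain C3 joined to benzofuran C-4 of the trans unit; C3 epimers), via aryne 18 (not isolated)
Conditions: lithium 2,2,6,6-tetramethylpiperidide (3.5 equiv), THF (high dilution), −78 to −20 °C; aq NH4Cl
Reagents that add atoms: none
Why: Intramolecular aryne α-arylation of a ketone enolate: the base gives the phenoxide and the only possible enolate (C3), lithiates next to the remaining chlorine (lithiation between the two oxygens is reversible and unproductive), and the aryne is attacked at C-4, meta to benzyloxy, closing the eight-membered ring; no second carbon nucleophile exists, so no seven-membered ring can form, and the base-labile C3 centre is carried as an epimer mixture.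

Step 11
Reactants: 19 ketone of the first eight-membered ring
Product: 20 benzylic alcohol of the first eight-membered ring (epimers at C3 and C4)
Conditions: NaBH4, THF/MeOH, 0 °C
Reagents that add atoms: none
Why: Borohydride reduction of the aryl ketone; the carbinol configuration is irrelevant because the centre is ionised in step 12.

Step 12
Reactants: 20 benzylic alcohol; 9 cis unit
Product: 21 compound of the first eight-membered ring carrying the cis unit on C4 (C1 R, C3 R, C4 R)
Conditions: cis unit in excess (1.5 equiv), N-triflylphosphoramide of 3,3'-bis(2,4,6-triisopropylphenyl)-1,1'-bi-2-naphthol (10 mol%, matched enantiomer), CH2Cl2, 4 Å MS, −40 °C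
Reagents that add atoms: none
Why: Brønsted-acid Friedel–Crafts benzylation with loss of water: the 4-benzyloxybenzylic cation at C4 (in equilibrium with the C3=C4 alkene by loss of the C3 proton, which lets C3 equilibrate) is trapped by the resorcinol ring of the cis unit at C-2; no arene of the alcohol can reach the cation without a meta-bridged ring, reprotonation at C3 and attack at C4 should occur on the open face of the eight-membered ring within the chiral ion pair (1,2-induction from the adjacent ring centre), and the low temperature and catalytic acid loading should leave the cis C2–O bond intact.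

Step 13
Reactants: 21 Friedel–Crafts product
Product: 23 4-hydroxyphenyl alkene (C1=C2), via quinone methide 22 (not isolated)
Conditions: DDQ (1.05 equiv), CH2Cl2, −20 °C; then Et3N
Reagents that add atoms: none
Why: DDQ dehydrogenation of the 4-hydroxyphenyl-substituted methine to the p-quinone methide (only C1–H is activated by a free phenol), then amine-catalysed tautomerisation to the alkene, whose geometry is fixed as cis within the eight-membered ring.

Step 14
Reactants: 23 alkene phenol
Product: 25 bicyclic tetrasubstituted alkene (both eight-membered rings closed), via aryne 24 (not isolated)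
Conditions: lithium 2,2,6,6-tetramethylpiperidide (2.5 equiv), THF (high dilution), −78 to −20 °C; aq NH4Cl
Reagents that add atoms: none
Why: Proposed new method: the phenoxide of 23 is a vinylogous enolate whose only reachable nucleophilic carbon is the alkene CH (C2, para-conjugated with O−); ortho-lithiation next to chlorine and loss of LiCl give the aryne on the cis unit, C2 adds to benzofuran C-4 (meta to benzyloxy) to close the second eight-membered ring, and the quinone methide so formed tautomerises to the tetrasubstituted alkene by amine-mediated proton transfer from C2 to the C-5 aryl anion; the closest known reaction types are the C-arylation of phenoxides by arynes generated from chloroarenes with lithium amide bases and the aryne α-arylation of enolates used in step 10.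

Step 15
Reactants: 25 tetrasubstituted alkene
Product: 26 nona-O-benzyl ether of the target
Conditions: (S)-TRIP [3,3'-bis(2,4,6-triisopropylphenyl)-1,1'-binaphthyl-2,2'-diyl hydrogen phosphate] (10 mol%), diethyl 2,6-dimethyl-1,4-dihydropyridine-3,5-dicarboxylate, toluene, 40 °C
Reagents that add atoms: none
Why: Chiral-phosphoric-acid-catalysed transfer hydrogenation of a hydroxyphenyl alkene through its p-quinone methide tautomer: reversible protonation at C2 should settle that centre on the less strained face of the bicyclic core (C2 S) and hydride from the dihydropyridine should then reach C1 from the open face within the chiral ion pair (C1 R), with the catalyst enantiomer chosen to match; a C1 epimer can be returned to 25 under the conditions of step 13.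

Step 16
Reactants: 26 nona-O-benzyl ether
Product: 27 target
Conditions: BCl3, pentamethylbenzene, CH2Cl2, −78 °C; then MeOH, aq work-up
Reagents that add atoms: none
Why: Lewis-acid debenzylation with a non-basic cation scavenger at low temperature, which should cleave the nine benzyl ethers without reducing or ionising the two dihydrobenzofuran C2–O bonds.

**Compound list**

1 | 4-bromo-2,6-dichlorophenol | Oc1c(Cl)cc(Br)cc1Cl | starting material
2 | 2-(benzyloxy)-5-bromo-1,3-dichlorobenzene | Clc1cc(Br)cc(Cl)c1OCc1ccccc1 | intermediate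
3 | 1-[4-(benzyloxy)phenyl]ethanone | CC(=O)c1ccc(OCc2ccccc2)cc1 | starting material
4 | 1,3-bis(benzyloxy)-5-bromobenzene | Brc1cc(OCc2ccccc2)cc(OCc2ccccc2)c1 | starting material
5 | 1-[4-(benzyloxy)phenyl]-2-[3,5-bis(benzyloxy)phenyl]ethan-1-one | O=C(Cc1cc(OCc2ccccc2)cc(OCc2ccccc2)c1)c1ccc(OCc2ccccc2)cc1 | intermediate
6 | racemic 1-[4-(benzyloxy)phenyl]-2-[4-(benzyloxy)-3,5-dichlorophenyl]-2-[3,5-bis(benzyloxy)phenyl]ethan-1-one | O=C(c1ccc(OCc2ccccc2)cc1)C(c1cc(OCc2ccccc2)cc(OCc2ccccc2)c1)c1cc(Cl)c(OCc2ccccc2)c(Cl)c1 | intermediate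
7 | chloroaryne from 6 (lithium enolate in the flask, drawn as the neutral ketone) | O=C(c1ccc(OCc2ccccc2)cc1)C(c1cc(OCc2ccccc2)cc(OCc2ccccc2)c1)C1=CC(Cl)=C(OCc2ccccc2)C#C1 | intermediate
8 | 6-(benzyloxy)-2-[4-(benzyloxy)phenyl]-3-[3,5-bis(benzyloxy)phenyl]-5-chloro-1-benzofuran | c1c(OCc9ccccc9)cc(OCc9ccccc9)cc1-c1c2cc(Cl)c(OCc9ccccc9)cc2oc1-c1ccc(OCc9ccccc9)cc1 | intermediate
9 | (2R,3S)-6-(benzyloxy)-2-[4-(benzyloxy)phenyl]-3-[3,5-bis(benzyloxy)phenyl]-5-chloro-2,3-dihydro-1-benzofuran (cis unit) | c1c(OCc9ccccc9)cc(OCc9ccccc9)cc1[C@H]1c2c(cc(OCc9ccccc9)c(Cl)c2)O[C@H]1c1ccc(OCc9ccccc9)cc1 | intermediate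
10 | (2S,3S)-6-(benzyloxy)-2-[4-(benzyloxy)phenyl]-3-[3,5-bis(benzyloxy)phenyl]-5-chloro-2,3-dihydro-1-benzofuran (trans unit) | c1c(OCc9ccccc9)cc(OCc9ccccc9)cc1[C@H]1c2c(cc(OCc9ccccc9)c(Cl)c2)O[C@@H]1c1ccc(OCc9ccccc9)cc1 | intermediate
11 | 4-(4-hydroxyphenyl)-4-oxobutanoic acid | O=C(O)CCC(=O)c1ccc(O)cc1 | starting material
12 | 4-hydroxy-4-(4-hydroxyphenyl)butanoic acid | O=C(O)CCC(O)c1ccc(O)cc1 | intermediate
13 | racemic 5-(4-hydroxyphenyl)oxolan-2-one | O=C1CCC(c2ccc(O)cc2)O1 | intermediate
14 | 1-(benzyloxy)-4-bromobenzene | Brc1ccc(OCc2ccccc2)cc1 | starting material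
15 | [4-(benzyloxy)phenyl]lithium | [Li]c1ccc(OCc2ccccc2)cc1 | intermediate
16 | racemic 1-[4-(benzyloxy)phenyl]-4-hydroxy-4-(4-hydroxyphenyl)butan-1-one | OC(CCC(=O)c1ccc(OCc2ccccc2)cc1)c1ccc(O)cc1 | intermediate
17 | (4R)-1-[4-(benzyloxy)phenyl]-4-(4-hydroxyphenyl)-4-{2,4-bis(benzyloxy)-6-[(2S,3S)-trans unit-3-yl]phenyl}butan-1-one | Oc1ccc([C@@H](CCC(=O)c2ccc(OCc9ccccc9)cc2)c2c(OCc9ccccc9)cc(OCc9ccccc9)cc2[C@H]2c3c(cc(OCc9ccccc9)c(Cl)c3)O[C@@H]2c2ccc(OCc9ccccc9)cc2)cc1 | intermediate
18 | aryne from 17 (C-4≡C-5 of the trans unit, drawn in neutral form) | Oc1ccc([C@@H](CCC(=O)c2ccc(OCc9ccccc9)cc2)c2c(OCc9ccccc9)cc(OCc9ccccc9)cc2[C@H]2C3=C(C=C(OCc9ccccc9)C#C3)O[C@@H]2c2ccc(OCc9ccccc9)cc2)cc1 | intermediate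
19 | ketone of the first eight-membered ring: ring closed between chain C3 and benzofuran C-4 of the trans unit, 4-(benzyloxy)benzoyl on C3 (C1 R; C3 epimers) | Oc1ccc([C@@H]2c3c(OCc9ccccc9)cc(OCc9ccccc9)cc3[C@H]3c4c(cc(OCc9ccccc9)cc4C(C2)C(=O)c2ccc(OCc9ccccc9)cc2)O[C@@H]3c2ccc(OCc9ccccc9)cc2)cc1 | intermediate
20 | benzylic alcohol of the first eight-membered ring, from 19 (epimers at C3 and C4) | Oc1ccc([C@@H]2c3c(OCc9ccccc9)cc(OCc9ccccc9)cc3[C@H]3c4c(cc(OCc9ccccc9)cc4C(C2)C(O)c2ccc(OCc9ccccc9)cc2)O[C@@H]3c2ccc(OCc9ccccc9)cc2)cc1 | intermediate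
21 | compound of the first eight-membered ring with the cis unit joined through its resorcinol ring to C4 (C1 R, C3 R, C4 R) | Oc1ccc([C@@H]2c3c(OCc9ccccc9)cc(OCc9ccccc9)cc3[C@H]3c4c(cc(OCc9ccccc9)cc4[C@H](C2)[C@H](c5ccc(OCc9ccccc9)cc5)c5c(OCc9ccccc9)cc(OCc9ccccc9)cc5[C@H]5c6c(cc(OCc9ccccc9)c(Cl)c6)O[C@H]5c5ccc(OCc9ccccc9)cc5)O[C@@H]3c2ccc(OCc9ccccc9)cc2)cc1 | intermediate
22 | p-quinone methide from 21 (C1 exocyclic to the cyclohexadienone) | O=C1C=CC(=C2c3c(OCc9ccccc9)cc(OCc9ccccc9)cc3[C@H]3c4c(cc(OCc9ccccc9)cc4[C@H](C2)[C@H](c5ccc(OCc9ccccc9)cc5)c5c(OCc9ccccc9)cc(OCc9ccccc9)cc5[C@H]5c6c(cc(OCc9ccccc9)c(Cl)c6)O[C@H]5c5ccc(OCc9ccccc9)cc5)O[C@@H]3c2ccc(OCc9ccccc9)cc2)C=C1 | intermediate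
23 | 4-hydroxyphenyl alkene: C1=C2 double bond, cis within the eight-membered ring, C3 and C4 as in 21 | Oc1ccc(/C=2c3c(OCc9ccccc9)cc(OCc9ccccc9)cc3[C@H]3c4c(cc(OCc9ccccc9)cc4[C@H](\C=2)[C@H](c5ccc(OCc9ccccc9)cc5)c5c(OCc9ccccc9)cc(OCc9ccccc9)cc5[C@H]5c6c(cc(OCc9ccccc9)c(Cl)c6)O[C@H]5c5ccc(OCc9ccccc9)cc5)O[C@@H]3c2ccc(OCc9ccccc9)cc2)cc1 | intermediate
24 | aryne from 23 (C-4≡C-5 of the cis unit, drawn in neutral form) | Oc1ccc(/C=2c3c(OCc9ccccc9)cc(OCc9ccccc9)cc3[C@H]3c4c(cc(OCc9ccccc9)cc4[C@H](\C=2)[C@H](c5ccc(OCc9ccccc9)cc5)c5c(OCc9ccccc9)cc(OCc9ccccc9)cc5[C@H]5C6=C(C=C(OCc9ccccc9)C#C6)O[C@H]5c5ccc(OCc9ccccc9)cc5)O[C@@H]3c2ccc(OCc9ccccc9)cc2)cc1 | intermediate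
25 | bicyclic tetrasubstituted alkene: C2 joined to benzofuran C-4 of the cis unit, C1=C2 double bond | Oc1ccc(/C=2c3c(OCc9ccccc9)cc(OCc9ccccc9)cc3[C@H]3c4c(cc(OCc9ccccc9)cc4[C@H]4[C@H](c5ccc(OCc9ccccc9)cc5)c5c(OCc9ccccc9)cc(OCc9ccccc9)cc5[C@H]5c6c(cc(OCc9ccccc9)cc6/C=24)O[C@H]5c2ccc(OCc9ccccc9)cc2)O[C@@H]3c2ccc(OCc9ccccc9)cc2)cc1 | intermediate
26 | nona-O-benzyl ether of the target (free 4-hydroxyphenyl on C1; C1 R, C2 S, C3 R, C4 R) | Oc1ccc([C@@H]2c3c(OCc9ccccc9)cc(OCc9ccccc9)cc3[C@H]3c4c(cc(OCc9ccccc9)cc4[C@H]4[C@H](c5ccc(OCc9ccccc9)cc5)c5c(OCc9ccccc9)cc(OCc9ccccc9)cc5[C@H]5c6c(cc(OCc9ccccc9)cc6[C@H]24)O[C@H]5c2ccc(OCc9ccccc9)cc2)O[C@@H]3c2ccc(OCc9ccccc9)cc2)cc1 | intermediate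
27 | target, CNP0224452.3 | Oc1ccc([C@@H]2c3c(O)cc(O)cc3[C@H]3c4c(cc(O)cc4[C@H]4[C@H](c5ccc(O)cc5)c5c(O)cc(O)cc5[C@H]5c6c(cc(O)cc6[C@H]24)O[C@H]5c2ccc(O)cc2)O[C@@H]3c2ccc(O)cc2)cc1 | target

**Count and risks**

Total steps: 16. Longest linear sequence: 13 steps (step 1 or 2, then 3–6 and 9–16).

Steps most likely to fail:

Step 14 (proposed new method). The phenoxide may react through oxygen or a ring carbon of another molecule, or the aryne may be consumed by the amide base before the medium ring closes; the strong base may also open a dihydrobenzofuran by β-elimination of the aryloxide. Fallback by known chemistry, setting out from 23: bromination of the alkene CH with N-bromosuccinimide (addition, then loss of HBr through the quinone methide) should give the vinyl bromide F1. Palladium-catalysed intramolecular direct arylation at the C–H bond ortho to chlorine (Pd(OAc)2, PCy3·HBF4, K2CO3, pivalic acid, N,N-dimethylacetamide, 110 °C) should close the eight-membered ring to the chloro analogue F2. Hydrodechlorination (Pd(OAc)2, dicyclohexyl(2',6'-dimethoxybiphenyl-2-yl)phosphine, HCO2Na, DMF, 80 °C) returns to the route at 25.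

Step 10. Ring opening of the trans-dihydrobenzofuran by deprotonation at C-3 and loss of the aryloxide may compete with ortho-lithiation, and closure of the eight-membered ring on a short-lived aryne may be slow. Fallback, setting out from benzofuran 8 (with 16): the same phosphoric-acid Friedel–Crafts reaction (catalyst enantiomer chosen for C1 R) should give the benzofuran ketone F3, which has no base-labile C-3 hydrogen; the enolate–aryne closure then gives the ring-closed benzofuran ketone F4. Ruthenium–carbene hydrogenation as in step 5 (with the ligand enantiomer that furnishes furan C-2 R, C-3 S) gives the cis-dihydrobenzofuran ketone F5, and trifluoroacetic acid epimerises C-2, returning to the route at 19.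

Step 5. The tetrasubstituted, hindered furan double bond may be hydrogenated slowly or with poor facial selectivity. Fallback, setting out from ketone 6 and bypassing the benzofuran: Corey–Bakshi–Shibata reduction with one enantiomer of the oxazaborolidine (BH3·SMe2, THF) and chromatographic separation of the two C-2 epimers should give the (1R,2S)-alcohol F6; the other catalyst enantiomer gives the (1S,2S)-alcohol F7. Each alkoxide is closed onto the chloroaryne with lithium 2,2,6,6-tetramethylpiperidide, with retention at the carbinol carbon, returning to the route at 9 (from F6) and at 10 (from F7).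

**Further compounds**

F1 | step 14 | vinyl bromide: 23 with bromine on C2 of the chain | Oc1ccc(/C=2c3c(OCc9ccccc9)cc(OCc9ccccc9)cc3[C@H]3c4c(cc(OCc9ccccc9)cc4[C@H](\C=2Br)[C@H](c5ccc(OCc9ccccc9)cc5)c5c(OCc9ccccc9)cc(OCc9ccccc9)cc5[C@H]5c6c(cc(OCc9ccccc9)c(Cl)c6)O[C@H]5c5ccc(OCc9ccccc9)cc5)O[C@@H]3c2ccc(OCc9ccccc9)cc2)cc1
F2 | step 14 | chloro analogue of 25 (chlorine on C-5 of the cis unit) | Oc1ccc(/C=2c3c(OCc9ccccc9)cc(OCc9ccccc9)cc3[C@H]3c4c(cc(OCc9ccccc9)cc4[C@H]4[C@H](c5ccc(OCc9ccccc9)cc5)c5c(OCc9ccccc9)cc(OCc9ccccc9)cc5[C@H]5c6c(cc(OCc9ccccc9)c(Cl)c6/C=24)O[C@H]5c2ccc(OCc9ccccc9)cc2)O[C@@H]3c2ccc(OCc9ccccc9)cc2)cc1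
F3 | step 10 | benzofuran analogue of 17 (C1 R) | Oc1ccc([C@@H](CCC(=O)c2ccc(OCc9ccccc9)cc2)c2c(OCc9ccccc9)cc(OCc9ccccc9)cc2-c2c3cc(Cl)c(OCc9ccccc9)cc3oc2-c2ccc(OCc9ccccc9)cc2)cc1
F4 | step 10 | benzofuran analogue of 19 (C3 epimers) | Oc1ccc([C@@H]2c3c(OCc9ccccc9)cc(OCc9ccccc9)cc3-c3c4c(cc(OCc9ccccc9)cc4C(C2)C(=O)c2ccc(OCc9ccccc9)cc2)oc3-c2ccc(OCc9ccccc9)cc2)cc1
F5 | step 10 | cis-dihydrobenzofuran epimer of 19 (furan C-2 R, C-3 S) | Oc1ccc([C@@H]2c3c(OCc9ccccc9)cc(OCc9ccccc9)cc3[C@H]3c4c(cc(OCc9ccccc9)cc4C(C2)C(=O)c2ccc(OCc9ccccc9)cc2)O[C@H]3c2ccc(OCc9ccccc9)cc2)cc1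
F6 | step 5 | (1R,2S)-1-[4-(benzyloxy)phenyl]-2-[4-(benzyloxy)-3,5-dichlorophenyl]-2-[3,5-bis(benzyloxy)phenyl]ethan-1-ol | c1c(OCc9ccccc9)cc(OCc9ccccc9)cc1[C@H]([C@@H](O)c1ccc(OCc9ccccc9)cc1)c1cc(Cl)c(OCc9ccccc9)c(Cl)c1
F7 | step 5 | (1S,2S)-1-[4-(benzyloxy)phenyl]-2-[4-(benzyloxy)-3,5-dichlorophenyl]-2-[3,5-bis(benzyloxy)phenyl]ethan-1-ol | c1c(OCc9ccccc9)cc(OCc9ccccc9)cc1[C@H]([C@H](O)c1ccc(OCc9ccccc9)cc1)c1cc(Cl)c(OCc9ccccc9)c(Cl)c1
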